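The route rests on disconnecting ring H from the ether oxygen on C6 of ring G, the carbon flanked by oxygen-bearing C1 and C5. Ring H carries that oxygen at C1, hydrogens at C2 and C6 and three contiguous oxygens at C3–C5, exactly the pattern that a cyclobutenone–ynol ether benzannulation delivers. One thermal operation therefore builds the whole ring on an oxygen already in place, and no aryl–oxygen coupling at the most hindered phenol is needed. Its precursor is the ethynyl ether of a benzyl-protected ring G phenol, paired with 3-ethoxy-4-methoxycyclobutenone. Rings A–F are then joined convergently by fluoride displacement on fluorobenzaldehydes, aldehyde-to-phenol oxidation and copper-catalysed etherification, and all alkyl ethers are cleaved last.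

Key step: step 7

Assumption: the target has no stereocentre and its diaryl ethers are taken as freely rotating, so no stereocontrol is needed; rings are lettered A to H from the 2,4,6-trihydroxyphenyl end, and each ring is numbered from the carbon whose ether oxygen points towards ring A (ring A from its own ether carbon).

Step 1
Reactants: 1 methoxyacetyl chloride; 2 ethoxyacetylene
Product: 4 3-ethoxy-4-methoxycyclobut-2-en-1-one (racemic), via methoxyketene 3 (not isolated)
Conditions: Et3N (slow addition), 2 (2.5 equiv), Et2O, 0 °C to rt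
Reagents that add atoms: none
Why: Ketene–alkyne [2+2] cycloaddition: Et3N dehydrochlorinates 1 to methoxyketene, whose carbonyl carbon bonds to the nucleophilic CH terminus of the ynol ether, so that ethoxy should end at C3 and methoxy at C4; the C4 stereocentre forms as a racemate and is erased in step 7.

Step 2
Reactants: 5 3,4,5-trimethoxyphenol
Product: 7 6-hydroxy-2,3,4-trimethoxybenzaldehyde, via salicyl alcohol 6 (not isolated)
Conditions: MgCl2, Et3N, (CH2O)n, MeCN, reflux; then 1 M HCl
Reagents that add atoms: formaldehyde (as paraformaldehyde), C=O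
Why: Magnesium-mediated ortho-formylation of a phenol (Casnati–Skattebøl): the magnesium phenoxide is hydroxymethylated at the ortho carbon and a second formaldehyde oxidises the benzylic alkoxide by hydride transfer; both ortho positions of 5 are equivalent, so a single aldehyde is expected.

Step 3
Reactants: 7 6-hydroxy-2,3,4-trimethoxybenzaldehyde
Product: 8 6-(benzyloxy)-2,3,4-trimethoxybenzaldehyde
Conditions: BnBr, K2CO3, DMF, rt
Reagents that add atoms: benzyl bromide, BrCc1ccccc1
Why: Williamson etherification (SN2) of the phenoxide with a benzylic bromide; benzyl is chosen because it should survive base, n-BuLi at −78 °C and the thermal key step and is later removed by hydrogenolysis without touching methyl or ethyl ethers.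

Step 4
Reactants: 8 6-(benzyloxy)-2,3,4-trimethoxybenzaldehyde
Product: 10 6-(benzyloxy)-2,3,4-trimethoxyphenol, via aryl formate 9 (not isolated)
Conditions: mCPBA, CH2Cl2, 0 °C to rt; aq NaHCO3 wash; then K2CO3 (cat.), MeOH, rt
Reagents that add atoms: 3-chloroperoxybenzoic acid (mCPBA), OOC(=O)c1cccc(Cl)c1
Why: Baeyer–Villiger oxidation of an electron-rich aryl aldehyde (Dakin-type): the aryl group flanked by two alkoxy substituents migrates to oxygen in the peracid adduct, and catalytic methanolysis of the formate should release the doubly ortho-substituted phenol.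

Step 5
Reactants: 10 6-(benzyloxy)-2,3,4-trimethoxyphenol; 11 trichloroethylene
Product: 13 1-(benzyloxy)-2-{[(E)-1,2-dichloroethenyl]oxy}-3,4,5-trimethoxybenzene, via dichloroacetylene 12 (not isolated)
Conditions: K2CO3, DMF, 70 °C
Reagents that add atoms: none
Why: Base-mediated vinylation of a phenol with trichloroethylene (elimination–addition): dehydrochlorination gives dichloroacetylene, a slim linear electrophile to which the hindered phenoxide adds in anti fashion to give the (E)-dichlorovinyl ether, so the crowded oxygen is functionalised without any aryl–oxygen coupling.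

Step 6
Reactants: 13 1-(benzyloxy)-2-{[(E)-1,2-dichloroethenyl]oxy}-3,4,5-trimethoxybenzene
Product: 16 1-(benzyloxy)-2-(ethynyloxy)-3,4,5-trimethoxybenzene, via chloroalkyne 14 (not isolated), via lithium acetylide 15 (not isolated)
Conditions: n-BuLi (2.2 equiv), Et2O, −78 to −40 °C; then H2O, −78 °C
Reagents that add atoms: none
Why: Ynol ether synthesis by elimination and halogen–lithium exchange: n-BuLi removes the vinylic hydrogen with loss of chloride to give the chloroalkyne, a second equivalent exchanges chlorine for lithium, and water protonates the acetylide; at −78 °C neither the benzyl ether nor the ring hydrogen should be metalated competitively.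

Step 7
Reactants: 16 1-(benzyloxy)-2-(ethynyloxy)-3,4,5-trimethoxybenzene; 4 3-ethoxy-4-methoxycyclobut-2-en-1-one
Product: 21 3-[6-(benzyloxy)-2,3,4-trimethoxyphenoxy]-5-ethoxy-4-methoxyphenol, via vinylketene 17 (not isolated), via cyclobutenone adduct 18 (not isolated), via dienylketene 19 (not isolated), via cyclohexadienone 20 (not isolated)
Conditions: 4 (2 equiv), PhMe, 80 to 110 °C, sealed tube; then KOH, MeOH, rt
Reagents that add atoms: none
Why: Danheiser benzannulation: heat opens cyclobutenone 4 by 4π-electrocyclic ring opening to vinylketene 17, which adds to ynol ether 16 in a [2+2] cycloaddition to give 4-vinylcyclobutenone 18; a second 4π opening gives dienylketene 19, 6π-electrocyclisation gives cyclohexadienone 20, and enolisation gives phenol 21. The closest known reaction is the benzannulation of cyclobutenones with alkoxy- and siloxyalkynes to resorcinol monoethers; the aryloxyalkyne belongs to the same ynol ether class and, lacking a β-hydrogen on the oxygen substituent, cannot fragment by retro-ene loss of an alkene as alkyl ynol ethers do. Ring H is closed by thermal disrotatory 6π-electrocyclisation between the ketene carbonyl carbon and the methoxy-bearing diene terminus, which re-forms the bond cleaved in the first ring opening after the [2+2] step has made the two new carbon–carbon bonds. No stereocentre survives, since the sp3 carbons of 4, 18 and 20 all become aromatic carbons. The step needs one regiochemical outcome, ketene carbonyl carbon to the alkyne CH and ketene α-carbon to the oxygen-bearing alkyne carbon, and the donor oxygen of the ynol ether secures it by making the terminal carbon the nucleophilic end. The closing treatment with KOH in MeOH should return any product phenol that was acylated by excess ketene.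

Step 8
Reactants: 21 3-[6-(benzyloxy)-2,3,4-trimethoxyphenoxy]-5-ethoxy-4-methoxyphenol
Product: 22 1-(benzyloxy)-2-(3-ethoxy-4,5-dimethoxyphenoxy)-3,4,5-trimethoxybenzene
Conditions: MeI, K2CO3, acetone, reflux
Reagents that add atoms: iodomethane, CI
Why: Williamson O-methylation (SN2) caps the new ring H phenol so that, after debenzylation, ring G offers the only free hydroxyl.

Step 9
Reactants: 22 1-(benzyloxy)-2-(3-ethoxy-4,5-dimethoxyphenoxy)-3,4,5-trimethoxybenzene
Product: 23 2-(3-ethoxy-4,5-dimethoxyphenoxy)-3,4,5-trimethoxyphenol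
Conditions: H2 (1 atm), Pd/C, EtOAc–MeOH, rt
Reagents that add atoms: none
Why: Catalytic hydrogenolysis of a benzyl aryl ether: only the benzylic C–O bond is cleaved, since methyl, ethyl and diaryl ethers are inert and the molecule holds no halogen or reducible π bond at this stage.

Step 10
Reactants: 23 2-(3-ethoxy-4,5-dimethoxyphenoxy)-3,4,5-trimethoxyphenol; 24 4-bromo-2-fluoro-6-methoxybenzaldehyde
Product: 25 4-bromo-2-[2-(3-ethoxy-4,5-dimethoxyphenoxy)-3,4,5-trimethoxyphenoxy]-6-methoxybenzaldehyde
Conditions: K2CO3, DMF, 90 °C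
Reagents that add atoms: none
Why: Nucleophilic aromatic substitution (SNAr): the ortho-formyl group stabilises the anionic adduct at the fluorine-bearing carbon of 24, fluoride leaves far more readily than the bromide para to the aldehyde, and the bromide is thereby kept as the coupling handle for step 23.

Step 11
Reactants: 25 4-bromo-2-[2-(3-ethoxy-4,5-dimethoxyphenoxy)-3,4,5-trimethoxyphenoxy]-6-methoxybenzaldehyde
Product: 27 4-bromo-2-[2-(3-ethoxy-4,5-dimethoxyphenoxy)-3,4,5-trimethoxyphenoxy]-6-methoxyphenol, via aryl formate 26 (not isolated)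
Conditions: mCPBA, CH2Cl2, 0 °C to rt; aq NaHCO3 wash; then K2CO3 (cat.), MeOH, rt
Reagents that add atoms: 3-chloroperoxybenzoic acid (mCPBA), OOC(=O)c1cccc(Cl)c1
Why: Baeyer–Villiger oxidation (Dakin-type) of the 2,6-dioxygenated benzaldehyde with aryl migration, then formate methanolysis, turns the activating formyl group into the C4 oxygen of ring F; the aryl bromide and the ethers should be inert to the peracid at 0 °C.

Step 12
Reactants: 27 4-bromo-2-[2-(3-ethoxy-4,5-dimethoxyphenoxy)-3,4,5-trimethoxyphenoxy]-6-methoxyphenol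
Product: 28 5-bromo-1-[2-(3-ethoxy-4,5-dimethoxyphenoxy)-3,4,5-trimethoxyphenoxy]-2,3-dimethoxybenzene
Conditions: MeI, K2CO3, DMF, rt
Reagents that add atoms: iodomethane, CI
Why: Williamson O-methylation (SN2) of the flanked phenol with the small electrophile MeI completes ring F and leaves aryl bromide 28 without a free hydroxyl that could compete in step 23.

Step 13
Reactants: 29 5-bromo-1,2,3-trimethoxybenzene
Product: 31 5-fluoro-1,2,3-trimethoxybenzene, via aryllithium 30 (not isolated)
Conditions: n-BuLi, THF, −78 °C; then NFSI, −78 °C to rt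
Reagents that add atoms: N-fluorobenzenesulfonimide (NFSI), O=S(=O)(c1ccccc1)N(F)S(=O)(=O)c1ccccc1
Why: Bromine–lithium exchange followed by electrophilic fluorination of the aryllithium with an N–F reagent: exchange is fast at −78 °C and the unhindered aryl anion attacks the fluorine of NFSI, a standard conversion of an aryl bromide into an aryl fluoride.

Step 14
Reactants: 31 5-fluoro-1,2,3-trimethoxybenzene
Product: 34 6-fluoro-2,3,4-trimethoxybenzaldehyde, via aryllithium 32 (not isolated), via hemiaminal alkoxide 33 (not isolated)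
Conditions: n-BuLi, THF, −78 °C; then DMF, −78 °C; then 1 M HCl
Reagents that add atoms: N,N-dimethylformamide, CN(C)C=O
Why: Directed ortho-metalation and formylation: the hydrogen between fluorine and methoxy is the most acidic and both such sites of 31 are equivalent, so one regioisomer is expected; at −78 °C the ortho-fluoroaryllithium is trapped by DMF before it can lose LiF, and the transient racemic hemiaminal collapses to the aldehyde on acidification.

Step 15
Reactants: 35 2-bromo-3,4,5-trimethoxybenzaldehyde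
Product: 36 2-(2-bromo-3,4,5-trimethoxyphenyl)-1,3-dioxolane
Conditions: HOCH2CH2OH, TsOH (cat.), PhMe, reflux, Dean–Stark
Reagents that add atoms: ethylene glycol, OCCO
Why: Acid-catalysed acetalisation with azeotropic removal of water masks the aldehyde as a dioxolane that tolerates n-BuLi.

Step 16
Reactants: 36 2-(2-bromo-3,4,5-trimethoxyphenyl)-1,3-dioxolane
Product: 39 2-fluoro-3,4,5-trimethoxybenzaldehyde, via aryllithium 37 (not isolated), via fluoro acetal 38 (not isolated)
Conditions: n-BuLi, THF, −78 °C; then NFSI, −78 °C to rt; then 2 M HCl, THF, rt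
Reagents that add atoms: N-fluorobenzenesulfonimide (NFSI), O=S(=O)(c1ccccc1)N(F)S(=O)(=O)c1ccccc1; water, O
Why: Bromine–lithium exchange, electrophilic fluorination with NFSI and acidic hydrolysis of the dioxolane in the work-up: the site of fluorine is fixed by the site of bromine in 35, which avoids any regiochemical question.

Step 17
Reactants: 40 4-bromo-2,6-dimethoxyphenol; 34 6-fluoro-2,3,4-trimethoxybenzaldehyde
Product: 41 6-(4-bromo-2,6-dimethoxyphenoxy)-2,3,4-trimethoxybenzaldehyde
Conditions: Cs2CO3, DMSO, 100 °C, argon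
Reagents that add atoms: none
Why: SNAr on an ortho-fluorobenzaldehyde: the phenoxide of 40 displaces the formyl-activated fluoride, whose carbon has a hydrogen neighbour, while the aryl bromide is inert without a metal catalyst, so a bromo aldehyde spanning rings B and C should result.

Step 18
Reactants: 42 2,4,6-trimethoxyphenol; 41 6-(4-bromo-2,6-dimethoxyphenoxy)-2,3,4-trimethoxybenzaldehyde
Product: 43 6-[2,6-dimethoxy-4-(2,4,6-trimethoxyphenoxy)phenoxy]-2,3,4-trimethoxybenzaldehyde
Conditions: CuI (10 mol%), picolinic acid (20 mol%), K3PO4, DMSO, 90 °C, argon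
Reagents that add atoms: none
Why: Copper-catalysed Ullmann diaryl ether synthesis with picolinic acid as ligand, a system suited to ortho-substituted phenols: the doubly flanked phenol 42 meets an aryl bromide with two hydrogen neighbours, and the non-enolisable aldehyde should tolerate K3PO4.

Step 19
Reactants: 43 6-[2,6-dimethoxy-4-(2,4,6-trimethoxyphenoxy)phenoxy]-2,3,4-trimethoxybenzaldehyde
Product: 45 6-[2,6-dimethoxy-4-(2,4,6-trimethoxyphenoxy)phenoxy]-2,3,4-trimethoxyphenol, via aryl formate 44 (not isolated)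
Conditions: mCPBA, CH2Cl2, 0 °C; aq NaHCO3 wash; then K2CO3 (cat.), MeOH, rt
Reagents that add atoms: 3-chloroperoxybenzoic acid (mCPBA), OOC(=O)c1cccc(Cl)c1
Why: Baeyer–Villiger oxidation (Dakin-type) and formate methanolysis convert the ring C aldehyde, primed for aryl migration by its ortho aryloxy, ortho methoxy and para methoxy groups, into the flanked C2 phenol; short exposure at 0 °C should limit oxidation of the electron-rich ring A.

Step 20
Reactants: 40 4-bromo-2,6-dimethoxyphenol; 39 2-fluoro-3,4,5-trimethoxybenzaldehyde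
Product: 46 2-(4-bromo-2,6-dimethoxyphenoxy)-3,4,5-trimethoxybenzaldehyde
Conditions: Cs2CO3, DMSO, 120 °C, argon
Reagents that add atoms: none
Why: SNAr that forms the ether with four ortho substituents: the coplanar ortho-formyl group activates the fluoride of 39 and the nucleophile approaches perpendicular to the ring plane, which eases the crowding, while the methoxy groups ortho and para to fluorine retard the step and call for Cs2CO3 in DMSO at 120 °C.

Step 21
Reactants: 45 6-[2,6-dimethoxy-4-(2,4,6-trimethoxyphenoxy)phenoxy]-2,3,4-trimethoxyphenol; 46 2-(4-bromo-2,6-dimethoxyphenoxy)-3,4,5-trimethoxybenzaldehyde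
Product: 47 2-(4-{6-[2,6-dimethoxy-4-(2,4,6-trimethoxyphenoxy)phenoxy]-2,3,4-trimethoxyphenoxy}-2,6-dimethoxyphenoxy)-3,4,5-trimethoxybenzaldehyde
Conditions: CuI (10 mol%), picolinic acid (20 mol%), K3PO4, DMSO, 90 °C, argon
Reagents that add atoms: none
Why: Ullmann diaryl ether synthesis (CuI, picolinic acid): the hindered ring C phenol of 45 couples at the bromide of ring D in 46, which has two hydrogen neighbours, the same pairing of partners as in step 18.

Step 22
Reactants: 47 the rings A–E aldehyde
Product: 49 2-(4-{6-[2,6-dimethoxy-4-(2,4,6-trimethoxyphenoxy)phenoxy]-2,3,4-trimethoxyphenoxy}-2,6-dimethoxyphenoxy)-3,4,5-trimethoxyphenol, via aryl formate 48 (not isolated)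
Conditions: mCPBA, CH2Cl2, 0 °C; aq NaHCO3 wash; then K2CO3 (cat.), MeOH, rt
Reagents that add atoms: 3-chloroperoxybenzoic acid (mCPBA), OOC(=O)c1cccc(Cl)c1
Why: Baeyer–Villiger oxidation (Dakin-type) with migration of the ortho-aryloxy, para-methoxy aryl group, then formate methanolysis, should unveil the ring E phenol at C2, next to a ring hydrogen.

Step 23
Reactants: 49 the rings A–E phenol; 28 5-bromo-1-[2-(3-ethoxy-4,5-dimethoxyphenoxy)-3,4,5-trimethoxyphenoxy]-2,3-dimethoxybenzene
Product: 50 the fully O-alkylated octamer, 1-[2-(3-ethoxy-4,5-dimethoxyphenoxy)-3,4,5-trimethoxyphenoxy]-2,3-dimethoxy-5-[2-(4-{6-[2,6-dimethoxy-4-(2,4,6-trimethoxyphenoxy)phenoxy]-2,3,4-trimethoxyphenoxy}-2,6-dimethoxyphenoxy)-3,4,5-trimethoxyphenoxy]benzene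
Conditions: CuI (20 mol%), picolinic acid (40 mol%), K3PO4, DMSO, 90 °C, argon
Reagents that add atoms: none
Why: Ullmann diaryl ether synthesis joins the two halves: phenol 49 has one ortho substituent and bromide 28 has none, the least hindered ether bond of the chain, which is why the fragment union is placed here.

Step 24
Reactants: 50 the fully O-alkylated octamer
Product: 51 CNP0309601.0, the octamer with all twenty-one oxygens of 50 as free hydroxyls
Conditions: BBr3 (excess), CH2Cl2, −78 °C to rt, argon; then H2O, 0 °C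
Reagents that add atoms: none
Why: Lewis acid cleavage of aryl alkyl ethers: BBr3 coordinates each alkoxy oxygen and bromide removes the methyl or ethyl group by SN2, whereas the diaryl ether oxygens carry no sp3 carbon and stay intact; hydrolysis of the aryl borates should release all twenty-one hydroxyls.

Compound list

1 | methoxyacetyl chloride | COCC(=O)Cl | starting material
2 | ethoxyacetylene (ethoxyethyne) | C#COCC | starting material
3 | methoxyketene | COC=C=O | intermediate (not isolated)
4 | 3-ethoxy-4-methoxycyclobut-2-en-1-one (racemic) | O=C1C=C(OCC)C1OC | intermediate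
5 | 3,4,5-trimethoxyphenol | COc1cc(O)cc(OC)c1OC | starting material
6 | 2-(hydroxymethyl)-3,4,5-trimethoxyphenol (present as its magnesium salt) | OCc1c(O)cc(OC)c(OC)c1OC | intermediate (not isolated)
7 | 6-hydroxy-2,3,4-trimethoxybenzaldehyde | O=Cc1c(O)cc(OC)c(OC)c1OC | intermediate
8 | 6-(benzyloxy)-2,3,4-trimethoxybenzaldehyde | O=Cc1c(OCc2ccccc2)cc(OC)c(OC)c1OC | intermediate
9 | 6-(benzyloxy)-2,3,4-trimethoxyphenyl formate | O=COc1c(OCc2ccccc2)cc(OC)c(OC)c1OC | intermediate (not isolated)
10 | 6-(benzyloxy)-2,3,4-trimethoxyphenol | Oc1c(OCc2ccccc2)cc(OC)c(OC)c1OC | intermediate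
11 | trichloroethylene | ClC=C(Cl)Cl | starting material
12 | dichloroacetylene | ClC#CCl | intermediate (not isolated)
13 | 1-(benzyloxy)-2-{[(E)-1,2-dichloroethenyl]oxy}-3,4,5-trimethoxybenzene | Cl/C=C(/Cl)Oc1c(OCc2ccccc2)cc(OC)c(OC)c1OC | intermediate
14 | 1-(benzyloxy)-2-[(chloroethynyl)oxy]-3,4,5-trimethoxybenzene | ClC#COc1c(OCc2ccccc2)cc(OC)c(OC)c1OC | intermediate (not isolated)
15 | lithium acetylide of 16, {[6-(benzyloxy)-2,3,4-trimethoxyphenoxy]ethynyl}lithium | [Li]C#COc1c(OCc2ccccc2)cc(OC)c(OC)c1OC | intermediate (not isolated)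
16 | 1-(benzyloxy)-2-(ethynyloxy)-3,4,5-trimethoxybenzene (ring G ynol ether) | C#COc1c(OCc2ccccc2)cc(OC)c(OC)c1OC | intermediate
17 | (Z)-3-ethoxy-4-methoxybuta-1,3-dien-1-one (vinylketene, methoxy rotated outward) | O=C=C/C(OCC)=C/OC | intermediate (not isolated)
18 | 3-[6-(benzyloxy)-2,3,4-trimethoxyphenoxy]-4-[(Z)-1-ethoxy-2-methoxyethenyl]cyclobut-2-en-1-one (racemic) | O=C1C=C(Oc2c(OCc3ccccc3)cc(OC)c(OC)c2OC)C1/C(OCC)=C/OC | intermediate (not isolated)
19 | (3E,5Z)-3-[6-(benzyloxy)-2,3,4-trimethoxyphenoxy]-5-ethoxy-6-methoxyhexa-1,3,5-trien-1-one (dienylketene) | O=C=C/C(Oc1c(OCc2ccccc2)cc(OC)c(OC)c1OC)=C\C(OCC)=C\OC | intermediate (not isolated)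
20 | 3-[6-(benzyloxy)-2,3,4-trimethoxyphenoxy]-5-ethoxy-6-methoxycyclohexa-2,4-dien-1-one (racemic) | O=C1C=C(Oc2c(OCc3ccccc3)cc(OC)c(OC)c2OC)C=C(OCC)C1OC | intermediate (not isolated)
21 | 3-[6-(benzyloxy)-2,3,4-trimethoxyphenoxy]-5-ethoxy-4-methoxyphenol (rings G–H) | Oc1cc(Oc2c(OCc3ccccc3)cc(OC)c(OC)c2OC)cc(OCC)c1OC | intermediate
22 | 1-(benzyloxy)-2-(3-ethoxy-4,5-dimethoxyphenoxy)-3,4,5-trimethoxybenzene | COc1cc(Oc2c(OCc3ccccc3)cc(OC)c(OC)c2OC)cc(OCC)c1OC | intermediate
23 | 2-(3-ethoxy-4,5-dimethoxyphenoxy)-3,4,5-trimethoxyphenol | COc1cc(Oc2c(O)cc(OC)c(OC)c2OC)cc(OCC)c1OC | intermediate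
24 | 4-bromo-2-fluoro-6-methoxybenzaldehyde | O=Cc1c(F)cc(Br)cc1OC | starting material
25 | 4-bromo-2-[2-(3-ethoxy-4,5-dimethoxyphenoxy)-3,4,5-trimethoxyphenoxy]-6-methoxybenzaldehyde | O=Cc1c(OC)cc(Br)cc1Oc1cc(OC)c(OC)c(OC)c1Oc1cc(OC)c(OC)c(OCC)c1 | intermediate
26 | 4-bromo-2-[2-(3-ethoxy-4,5-dimethoxyphenoxy)-3,4,5-trimethoxyphenoxy]-6-methoxyphenyl formate | O=COc1c(OC)cc(Br)cc1Oc1cc(OC)c(OC)c(OC)c1Oc1cc(OC)c(OC)c(OCC)c1 | intermediate (not isolated)
27 | 4-bromo-2-[2-(3-ethoxy-4,5-dimethoxyphenoxy)-3,4,5-trimethoxyphenoxy]-6-methoxyphenol | Oc1c(OC)cc(Br)cc1Oc1cc(OC)c(OC)c(OC)c1Oc1cc(OC)c(OC)c(OCC)c1 | intermediate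
28 | 5-bromo-1-[2-(3-ethoxy-4,5-dimethoxyphenoxy)-3,4,5-trimethoxyphenoxy]-2,3-dimethoxybenzene (rings F–H bromide) | COc1c(OC)cc(Br)cc1Oc1cc(OC)c(OC)c(OC)c1Oc1cc(OC)c(OC)c(OCC)c1 | intermediate
29 | 5-bromo-1,2,3-trimethoxybenzene | COc1cc(Br)cc(OC)c1OC | starting material
30 | (3,4,5-trimethoxyphenyl)lithium | [Li]c1cc(OC)c(OC)c(OC)c1 | intermediate (not isolated)
31 | 5-fluoro-1,2,3-trimethoxybenzene | COc1cc(F)cc(OC)c1OC | intermediate
32 | (6-fluoro-2,3,4-trimethoxyphenyl)lithium | [Li]c1c(F)cc(OC)c(OC)c1OC | intermediate (not isolated)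
33 | lithium (dimethylamino)(6-fluoro-2,3,4-trimethoxyphenyl)methanolate (racemic) | [Li+].[O-]C(N(C)C)c1c(F)cc(OC)c(OC)c1OC | intermediate (not isolated)
34 | 6-fluoro-2,3,4-trimethoxybenzaldehyde | O=Cc1c(F)cc(OC)c(OC)c1OC | intermediate
35 | 2-bromo-3,4,5-trimethoxybenzaldehyde | O=Cc1cc(OC)c(OC)c(OC)c1Br | starting material
36 | 2-(2-bromo-3,4,5-trimethoxyphenyl)-1,3-dioxolane | Brc1c(C2OCCO2)cc(OC)c(OC)c1OC | intermediate
37 | [2-(1,3-dioxolan-2-yl)-4,5,6-trimethoxyphenyl]lithium | [Li]c1c(C2OCCO2)cc(OC)c(OC)c1OC | intermediate (not isolated)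
38 | 2-(2-fluoro-3,4,5-trimethoxyphenyl)-1,3-dioxolane | Fc1c(C2OCCO2)cc(OC)c(OC)c1OC | intermediate (not isolated)
39 | 2-fluoro-3,4,5-trimethoxybenzaldehyde | O=Cc1cc(OC)c(OC)c(OC)c1F | intermediate
40 | 4-bromo-2,6-dimethoxyphenol | COc1cc(Br)cc(OC)c1O | starting material
41 | 6-(4-bromo-2,6-dimethoxyphenoxy)-2,3,4-trimethoxybenzaldehyde (rings B–C) | O=Cc1c(Oc2c(OC)cc(Br)cc2OC)cc(OC)c(OC)c1OC | intermediate
42 | 2,4,6-trimethoxyphenol | COc1cc(OC)c(O)c(OC)c1 | starting material
43 | 6-[2,6-dimethoxy-4-(2,4,6-trimethoxyphenoxy)phenoxy]-2,3,4-trimethoxybenzaldehyde (rings A–C) | O=Cc1c(Oc2c(OC)cc(Oc3c(OC)cc(OC)cc3OC)cc2OC)cc(OC)c(OC)c1OC | intermediate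
44 | 6-[2,6-dimethoxy-4-(2,4,6-trimethoxyphenoxy)phenoxy]-2,3,4-trimethoxyphenyl formate | O=COc1c(Oc2c(OC)cc(Oc3c(OC)cc(OC)cc3OC)cc2OC)cc(OC)c(OC)c1OC | intermediate (not isolated)
45 | 6-[2,6-dimethoxy-4-(2,4,6-trimethoxyphenoxy)phenoxy]-2,3,4-trimethoxyphenol | Oc1c(Oc2c(OC)cc(Oc3c(OC)cc(OC)cc3OC)cc2OC)cc(OC)c(OC)c1OC | intermediate
46 | 2-(4-bromo-2,6-dimethoxyphenoxy)-3,4,5-trimethoxybenzaldehyde (rings D–E) | O=Cc1cc(OC)c(OC)c(OC)c1Oc1c(OC)cc(Br)cc1OC | intermediate
47 | 2-(4-{6-[2,6-dimethoxy-4-(2,4,6-trimethoxyphenoxy)phenoxy]-2,3,4-trimethoxyphenoxy}-2,6-dimethoxyphenoxy)-3,4,5-trimethoxybenzaldehyde (rings A–E) | O=Cc1cc(OC)c(OC)c(OC)c1Oc1c(OC)cc(Oc2c(Oc3c(OC)cc(Oc4c(OC)cc(OC)cc4OC)cc3OC)cc(OC)c(OC)c2OC)cc1OC | intermediate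
48 | formate of 49, the aryl formate from Baeyer–Villiger oxidation of 47 | O=COc1cc(OC)c(OC)c(OC)c1Oc1c(OC)cc(Oc2c(Oc3c(OC)cc(Oc4c(OC)cc(OC)cc4OC)cc3OC)cc(OC)c(OC)c2OC)cc1OC | intermediate (not isolated)
49 | 2-(4-{6-[2,6-dimethoxy-4-(2,4,6-trimethoxyphenoxy)phenoxy]-2,3,4-trimethoxyphenoxy}-2,6-dimethoxyphenoxy)-3,4,5-trimethoxyphenol | Oc1cc(OC)c(OC)c(OC)c1Oc1c(OC)cc(Oc2c(Oc3c(OC)cc(Oc4c(OC)cc(OC)cc4OC)cc3OC)cc(OC)c(OC)c2OC)cc1OC | intermediate
50 | fully O-alkylated octamer (twenty methyl ethers and the ring H ethyl ether; systematic name in step 23) | COc1c(OC)cc(Oc2cc(OC)c(OC)c(OC)c2Oc2c(OC)cc(Oc3c(Oc4c(OC)cc(Oc5c(OC)cc(OC)cc5OC)cc4OC)cc(OC)c(OC)c3OC)cc2OC)cc1Oc1cc(OC)c(OC)c(OC)c1Oc1cc(OC)c(OC)c(OCC)c1 | intermediate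
51 | CNP0309601.0 (octameric polyphenol, rings A–H, twenty-one free hydroxyls) | Oc1cc(O)c(Oc2cc(O)c(Oc3cc(O)c(O)c(O)c3Oc3cc(O)c(Oc4c(Oc5cc(O)c(O)c(Oc6cc(O)c(O)c(O)c6Oc6cc(O)c(O)c(O)c6)c5)cc(O)c(O)c4O)c(O)c3)c(O)c2)c(O)c1 | target

Total step count: 24.
Longest linear sequence: 13 steps (steps 2 to 12, then 23 and 24; 5 → 7 → 8 → 10 → 13 → 16 → 21 → 22 → 23 → 25 → 27 → 28 → 50 → 51).

Steps most likely to fail

1. Step 7. The terminal aryloxyalkyne may oligomerise, or the vinylketene may dimerise, faster than the two combine, because the 3-ethoxy group stabilises the cyclobutenone as a vinylogous ester and raises the temperature needed for ring opening. The fallback sets out from phenol 10 and returns to the route at 22. Purchased 5-bromo-2,3-dimethoxybenzaldehyde is oxidised with mCPBA to 5-bromo-2,3-dimethoxyphenyl formate F1, which catalytic K2CO3 in MeOH cleaves to 5-bromo-2,3-dimethoxyphenol F2. Ethylation (EtI, K2CO3, DMF) gives 5-bromo-1-ethoxy-2,3-dimethoxybenzene F3, a ready-made ring H. Ullmann coupling of F3 with 10 (CuI, picolinic acid, K3PO4, DMSO, 90 °C), a hindered phenol with an unhindered bromide as in step 18, should give 22. Steps 1 and 5 to 8 are then bypassed and ring H is brought in whole instead of being built.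

2. Step 20. Substitution at a fluorine-bearing carbon flanked by formyl and methoxy, by a phenoxide that is itself flanked twice, may be too slow, so that base-induced decay of the aldehyde at 120 °C wins. The fallback sets out from phenol 10 and returns at 49; it reverses the polarity and installs the flanking methoxy groups of ring D only after the ether bond exists. Phenol 10 and the known dialdehyde 5-bromo-2-fluorobenzene-1,3-dicarbaldehyde (purchased; K2CO3, DMF, rt to 50 °C), whose fluoride lies between two formyl groups and is displaced readily, give 5-bromo-2-[6-(benzyloxy)-2,3,4-trimethoxyphenoxy]benzene-1,3-dicarbaldehyde F4. Double Baeyer–Villiger oxidation (mCPBA) gives 5-bromo-2-[6-(benzyloxy)-2,3,4-trimethoxyphenoxy]-1,3-phenylene diformate F5, and methanolysis gives 5-bromo-2-[6-(benzyloxy)-2,3,4-trimethoxyphenoxy]benzene-1,3-diol F6. Methylation (MeI, K2CO3) gives 1-(benzyloxy)-2-(4-bromo-2,6-dimethoxyphenoxy)-3,4,5-trimethoxybenzene F7. Ullmann coupling of F7 with phenol 45 (CuI, picolinic acid, K3PO4, DMSO) gives the rings A–E benzyl ether F8, which is 49 with its hydroxyl benzylated, and hydrogenolysis (H2, Pd/C) gives 49. Steps 15, 16 and 20 to 22 are bypassed.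

3. Step 24. Some of the twenty-one alkyl groups, above all the ethyl group and the doubly flanked methoxy groups, may resist cleavage, and the free polyphenol may oxidise in air during isolation, so that no pure product is obtained. The fallback sets out from 50 and returns at 51. The BBr3 dealkylation is run as in step 24, but the crude polyphenol is not isolated; it is acetylated at once (Ac2O, pyridine, DMAP) to the henicosaacetate of the target F9. F9 is stable to air and to silica, so partly dealkylated material can be separated and returned to BBr3. Methanolysis of purified F9 with anhydrous HCl in MeOH under argon should then release 51.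

Further compounds

F1 | step 7 | 5-bromo-2,3-dimethoxyphenyl formate | O=COc1cc(Br)cc(OC)c1OC
F2 | step 7 | 5-bromo-2,3-dimethoxyphenol | Oc1cc(Br)cc(OC)c1OC
F3 | step 7 | 5-bromo-1-ethoxy-2,3-dimethoxybenzene | CCOc1cc(Br)cc(OC)c1OC
F4 | step 20 | 5-bromo-2-[6-(benzyloxy)-2,3,4-trimethoxyphenoxy]benzene-1,3-dicarbaldehyde | O=Cc1cc(Br)cc(C=O)c1Oc1c(OCc2ccccc2)cc(OC)c(OC)c1OC
F5 | step 20 | 5-bromo-2-[6-(benzyloxy)-2,3,4-trimethoxyphenoxy]-1,3-phenylene diformate | O=COc1cc(Br)cc(OC=O)c1Oc1c(OCc2ccccc2)cc(OC)c(OC)c1OC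
F6 | step 20 | 5-bromo-2-[6-(benzyloxy)-2,3,4-trimethoxyphenoxy]benzene-1,3-diol | Oc1cc(Br)cc(O)c1Oc1c(OCc2ccccc2)cc(OC)c(OC)c1OC
F7 | step 20 | 1-(benzyloxy)-2-(4-bromo-2,6-dimethoxyphenoxy)-3,4,5-trimethoxybenzene | COc1cc(Br)cc(OC)c1Oc1c(OCc2ccccc2)cc(OC)c(OC)c1OC
F8 | step 20 | rings A–E benzyl ether (49 with its hydroxyl benzylated) | c1ccccc1COc1cc(OC)c(OC)c(OC)c1Oc1c(OC)cc(Oc2c(Oc3c(OC)cc(Oc4c(OC)cc(OC)cc4OC)cc3OC)cc(OC)c(OC)c2OC)cc1OC
F9 | step 24 | henicosaacetate of the target (all twenty-one hydroxyls acetylated) | CC(=O)Oc1cc(OC(C)=O)c(Oc2cc(OC(C)=O)c(Oc3cc(OC(C)=O)c(OC(C)=O)c(OC(C)=O)c3Oc3cc(OC(C)=O)c(Oc4c(Oc5cc(OC(C)=O)c(OC(C)=O)c(Oc6cc(OC(C)=O)c(OC(C)=O)c(OC(C)=O)c6Oc6cc(OC(C)=O)c(OC(C)=O)c(OC(C)=O)c6)c5)cc(OC(C)=O)c(OC(C)=O)c4OC(C)=O)c(OC(C)=O)c3)c(OC(C)=O)c2)c(OC(C)=O)c1
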